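**Strategy.** Ring B is built by benzannulation, not by substitution of an existing arene. Its four contiguous groups (C1′ carbon, C2′ oxygen, C3′ alkenyl, C4′ oxygen) arise when a vinylketene, released by photochemical Wolff rearrangement of an acetal-bearing diazo enone, combines with a silyloxy enyne. One operation forges C5′–C6′, C4′–C5′, C2′–C3′ and C1′–C2′ and fixes the alkenyl chain between the two oxygens. The acetal carbon becomes C3. A phloroglucinol-derived ring A, prenylated between two equivalent ethers so that C6 is unambiguous, is joined as a deoxybenzoin, ring C is closed as an isoflavone, and C3 is set late by palladium-catalysed decarboxylative asymmetric protonation.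

Key step: step 5

Assumption: the route is written for the PHOX ligand enantiomer that gives the 3S ketone in step 18; a trial run shows which one this is.

**Route**

Step 1
Reactants: 1 2,2-dimethoxyacetaldehyde; 2 (acetylmethylene)triphenylphosphorane
Product: 3 (E)-5,5-dimethoxypent-3-en-2-one
Conditions: CH2Cl2, rt (1 used as its 60% aqueous solution)
Reagents that add atoms: none
Why: A stabilised keto ylide should olefinate the aldehyde with high E selectivity (Wittig reaction) while the acetal stays untouched.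

Step 2
Reactants: 3 (E)-5,5-dimethoxypent-3-en-2-one
Product: 5 (E)-1-diazo-5,5-dimethoxypent-3-en-2-one, via trifluoroacetyl diketone 4 (not isolated)
Conditions: LiN(SiMe3)2, THF, −78 °C; CF3CO2CH2CF3; aq. HCl wash; then MsN3, Et3N, H2O, MeCN, rt
Reagents that add atoms: methanesulfonyl azide CS(=O)(=O)N=[N+]=[N-]; 2,2,2-trifluoroethyl trifluoroacetate O=C(OCC(F)(F)F)C(F)(F)F (its atoms stay only in 4)
Why: The kinetic methyl enolate is trifluoroacetylated and the activated diketone should undergo detrifluoroacetylative diazo transfer, the standard entry to α,β-unsaturated diazo ketones.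

Step 3
Reactants: 6 isobutyraldehyde; 7 triethyl phosphonoacetate
Product: 8 ethyl (E)-4-methylpent-2-enoate
Conditions: NaH, THF, 0 °C → rt
Reagents that add atoms: none
Why: Horner–Wadsworth–Emmons olefination of an α-branched aldehyde should give the E enoate.

Step 4
Reactants: 8 ethyl (E)-4-methylpent-2-enoate
Product: 11 (E)-5-methyl-1-(triisopropylsilyloxy)hex-3-en-1-yne, via dibromo enolate 9 (not isolated), via lithium ynolate 10 (not isolated)
Conditions: CH2Br2, lithium 2,2,6,6-tetramethylpiperidide, THF, −78 °C; 8; LiN(SiMe3)2; n-BuLi, −78 °C → rt; i-Pr3SiCl, −78 → 0 °C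
Reagents that add atoms: dibromomethane BrCBr; chlorotriisopropylsilane CC(C)[Si](Cl)(C(C)C)C(C)C
Why: Kowalski ester-to-ynolate homologation moves the alkenyl group by a carbenoid 1,2-shift with retention of alkene geometry, and the bulky silyl chloride should cap the ynolate on oxygen.

Step 5
Reactants: 5 (E)-1-diazo-5,5-dimethoxypent-3-en-2-one; 11 (E)-5-methyl-1-(triisopropylsilyloxy)hex-3-en-1-yne
Product: 16 6-(dimethoxymethyl)-2-[(E)-3-methylbut-1-enyl]-3-(triisopropylsilyloxy)phenol, via vinylketene 12 (not isolated), via cyclobutenone 13 (not isolated), via dienylketene 14 (not isolated), via cyclohexadienone 15 (not isolated)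
Conditions: hν (medium-pressure Hg lamp, Vycor filter), ClCH2CH2Cl, rt; then 80 °C
Reagents that add atoms: none
Why: Light expels N2 from 5 and the alkenyl group shifts to the carbene carbon (Wolff rearrangement, forming C5′–C6′) to give vinylketene 12, whose C=C=O unit adds across the ynol ether of 11 in a [2+2] cycloaddition (C2′–C3′ and C4′–C5′) to give 13; warming opens 13 by 4π electrocyclic ring opening to dienylketene 14, which closes and enolises to 16. The closest known reaction type is the Danheiser benzannulation in its diazo ketone variant with silyloxyalkynes. Ring B is closed by a thermal disrotatory 6π electrocyclisation that forms C1′–C2′, and tautomerisation of dienone 15 makes it aromatic. No stereocentre is formed, and the E alkene of 11 is a spectator that should be carried through unchanged. The step needs the oxygen-free alkyne carbon, the one bearing the alkenyl chain, to bond to the ketene carbonyl carbon, which the polarisation of the ynol ether by its oxygen secures; reaction at the triple bond and not at either alkene is secured by the far higher nucleophilicity of the ynol ether.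

Step 6
Reactants: 16 6-(dimethoxymethyl)-2-[(E)-3-methylbut-1-enyl]-3-(triisopropylsilyloxy)phenol
Product: 18 2-methoxy-3-[(E)-3-methylbut-1-enyl]-4-(triisopropylsilyloxy)benzaldehyde, via methyl ether acetal 17 (not isolated)
Conditions: MeI, K2CO3, acetone, 50 °C; filter; then 1 M HCl, rt
Reagents that add atoms: iodomethane CI; water O
Why: Williamson methylation of the flanked phenol followed by mild acid hydrolysis of the benzylic dimethyl acetal should leave the hindered aryl silyl ether and the alkene intact.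

Step 7
Reactants: 18 2-methoxy-3-[(E)-3-methylbut-1-enyl]-4-(triisopropylsilyloxy)benzaldehyde
Product: 20 2-{2-methoxy-3-[(E)-3-methylbut-1-enyl]-4-(triisopropylsilyloxy)phenyl}acetaldehyde, via enol ether 19 (not isolated)
Conditions: Ph3P(CH2OMe)Cl, t-BuOK, THF, 0 °C → rt; then 2 M HCl, rt
Reagents that add atoms: (methoxymethyl)triphenylphosphonium chloride COC[P+](c1ccccc1)(c1ccccc1)c1ccccc1.[Cl-]; water O
Why: Wittig methoxymethylenation and hydrolysis of the enol ether is the standard one-carbon homologation of an aryl aldehyde, and the enol ether hydrolyses far faster than the hindered styrene can be protonated.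

Step 8
Reactants: 21 phloroglucinol
Product: 22 5-(triisopropylsilyloxy)benzene-1,3-diol
Conditions: i-Pr3SiCl (1 equiv), imidazole, DMF, 0 °C → rt, 21 in threefold excess
Reagents that add atoms: chlorotriisopropylsilane CC(C)[Si](Cl)(C(C)C)C(C)C
Why: Statistical monosilylation with the cheap triol in excess should favour the monoether, and the water-soluble triol is washed out.

Step 9
Reactants: 22 5-(triisopropylsilyloxy)benzene-1,3-diol
Product: 23 [3,5-bis(methoxymethoxy)phenoxy]triisopropylsilane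
Conditions: MeOCH2Cl, i-Pr2NEt, CH2Cl2, 0 °C → rt
Reagents that add atoms: chloromethyl methyl ether COCCl
Why: O-alkylation of both phenols with the chloromethyl ether under amine base gives the two acetal ethers that later direct metalation.

Step 10
Reactants: 23 [3,5-bis(methoxymethoxy)phenoxy]triisopropylsilane
Product: 25 [3,5-bis(methoxymethoxy)-4-(3-methylbut-2-enyl)phenoxy]triisopropylsilane, via aryllithium 24 (not isolated)
Conditions: n-BuLi, THF, 0 °C; CuI (10 mol %), prenyl bromide, −78 °C → rt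
Reagents that add atoms: 1-bromo-3-methylbut-2-ene CC(C)=CCBr
Why: Directed ortho-metalation occurs at the one position held between two acetal oxygens (the bulky silyl ether does not direct), and copper-catalysed allylation should place the prenyl group there.

Step 11
Reactants: 25 [3,5-bis(methoxymethoxy)-4-(3-methylbut-2-enyl)phenoxy]triisopropylsilane
Product: 26 3,5-bis(methoxymethoxy)-4-(3-methylbut-2-enyl)phenol
Conditions: Bu4NF, THF, 0 °C
Reagents that add atoms: none
Why: Fluoride cleaves the aryl silyl ether and leaves the acetal ethers and the alkene alone.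

Step 12
Reactants: 26 3,5-bis(methoxymethoxy)-4-(3-methylbut-2-enyl)phenol
Product: 27 5-(1-ethoxyethoxy)-1,3-bis(methoxymethoxy)-2-(3-methylbut-2-enyl)benzene (racemic at the acetal carbon)
Conditions: ethyl vinyl ether, pyridinium p-toluenesulfonate (cat.), CH2Cl2, rt
Reagents that add atoms: ethyl vinyl ether C=COCC
Why: Acid-catalysed addition of the phenol to the vinyl ether installs an acetal that directs the next metalation and is later removable without loss of the methoxymethyl ethers.

Step 13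
Reactants: 27 5-(1-ethoxyethoxy)-1,3-bis(methoxymethoxy)-2-(3-methylbut-2-enyl)benzene; 20 2-{2-methoxy-3-[(E)-3-methylbut-1-enyl]-4-(triisopropylsilyloxy)phenyl}acetaldehyde
Product: 30 1-[2-(1-ethoxyethoxy)-4,6-bis(methoxymethoxy)-5-(3-methylbut-2-enyl)phenyl]-2-{2-methoxy-3-[(E)-3-methylbut-1-enyl]-4-(triisopropylsilyloxy)phenyl}ethanol (diastereomer mixture), via aryllithium 28 (not isolated), via arylcerium dichloride 29 (not isolated)
Conditions: 27, n-BuLi, THF, 0 °C; CeCl3, −78 °C; then 20, −78 → 0 °C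
Reagents that add atoms: none
Why: Directed ortho-metalation at the only remaining ring C–H type (two positions equivalent by symmetry) and transmetalation to the weakly basic organocerium should give clean 1,2-addition to the enolisable aldehyde, and the new carbinol centre is unselective and is erased in step 14.

Step 14
Reactants: 30 the diaryl ethanol from step 13
Product: 31 1-[2-(1-ethoxyethoxy)-4,6-bis(methoxymethoxy)-5-(3-methylbut-2-enyl)phenyl]-2-{2-methoxy-3-[(E)-3-methylbut-1-enyl]-4-(triisopropylsilyloxy)phenyl}ethanone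
Conditions: Dess–Martin periodinane, NaHCO3, CH2Cl2, 0 °C → rt
Reagents that add atoms: none
Why: Buffered Dess–Martin oxidation converts the benzylic alcohol into the deoxybenzoin without touching acetals, alkenes or the silyl ether.

Step 15
Reactants: 31 the ethoxyethyl-protected deoxybenzoin
Product: 32 1-[2-hydroxy-4,6-bis(methoxymethoxy)-5-(3-methylbut-2-enyl)phenyl]-2-{2-methoxy-3-[(E)-3-methylbut-1-enyl]-4-(triisopropylsilyloxy)phenyl}ethanone
Conditions: pyridinium p-toluenesulfonate (cat.), MeOH, rt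
Reagents that add atoms: none
Why: Transacetalisation removes the acetaldehyde-derived acetal far faster than the formaldehyde-derived ones, so only the phenol that becomes O1 is freed.

Step 16
Reactants: 32 the 2-hydroxy deoxybenzoin
Product: 34 5,7-bis(methoxymethoxy)-3-{2-methoxy-3-[(E)-3-methylbut-1-enyl]-4-(triisopropylsilyloxy)phenyl}-6-(3-methylbut-2-enyl)-4H-chromen-4-one, via enaminone 33 (not isolated)
Conditions: Me2NCH(OMe)2, toluene, 90 °C
Reagents that add atoms: N,N-dimethylformamide dimethyl acetal COC(OC)N(C)C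
Why: Condensation at the active methylene gives an enaminone that the free phenol closes by addition–elimination, the classical deoxybenzoin route to isoflavones, and this closes ring C with C2 in place.

Step 17
Reactants: 34 the isoflavone
Product: 36 allyl 5,7-bis(methoxymethoxy)-3-{2-methoxy-3-[(E)-3-methylbut-1-enyl]-4-(triisopropylsilyloxy)phenyl}-6-(3-methylbut-2-enyl)-2H-chromen-4-yl carbonate, via lithium enolate 35 (not isolated)
Conditions: LiBH(s-Bu)3, THF, −78 °C; then ClCO2CH2CH=CH2, −78 → 0 °C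
Reagents that add atoms: allyl chloroformate C=CCOC(Cl)=O
Why: The bulky borohydride should add hydride to C2 of the chromone in a conjugate sense, and the regiodefined enolate is trapped on oxygen by the chloroformate (reductive enolate trapping).

Step 18
Reactants: 36 the allyl enol carbonate
Product: 37 (3S)-5,7-bis(methoxymethoxy)-3-{2-methoxy-3-[(E)-3-methylbut-1-enyl]-4-(triisopropylsilyloxy)phenyl}-6-(3-methylbut-2-enyl)chroman-4-one
Conditions: Pd2(dba)3 (5 mol %), (CF3)3-t-BuPHOX (12.5 mol %, enantiomer giving (3S)-37), Meldrum's acid (2.5 equiv), 1,4-dioxane, 40 °C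
Reagents that add atoms: none
Why: In this decarboxylative asymmetric protonation zerovalent palladium ionises the allyl carbonate, loss of CO2 leaves the same PHOX-bound palladium enolate that a β-keto allyl ester would give, and Meldrum's acid should protonate C3 on the face left open by the ligand, which sets the 3S centre under catalyst control.

Step 19
Reactants: 37 the protected (3S)-isoflavanone
Product: 38 (3S)-5,7-dihydroxy-3-{2-methoxy-3-[(E)-3-methylbut-1-enyl]-4-(triisopropylsilyloxy)phenyl}-6-(3-methylbut-2-enyl)chroman-4-one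
Conditions: 3 M HCl, MeOH, 40 °C, short reaction time
Reagents that add atoms: none
Why: Acid-catalysed transacetalisation to methanol removes both aryl methoxymethyl ethers while the aryl triisopropylsilyl ether survives.

Step 20
Reactants: 38 the 4′-silyl ether
Product: 39 (3S)-5,7-dihydroxy-3-{4-hydroxy-2-methoxy-3-[(E)-3-methylbut-1-enyl]phenyl}-6-(3-methylbut-2-enyl)chroman-4-one (target)
Conditions: HF·pyridine, pyridine, THF, 0 °C
Reagents that add atoms: none
Why: Buffered fluoride cleaves the aryl silyl ether under weakly acidic, non-enolising conditions, so the C3 configuration should be kept.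

**Compound list**

1 | 2,2-dimethoxyacetaldehyde | COC(OC)C=O | starting material
2 | (acetylmethylene)triphenylphosphorane | CC(=O)C=P(c1ccccc1)(c1ccccc1)c1ccccc1 | starting material
3 | (E)-5,5-dimethoxypent-3-en-2-one | COC(OC)/C=C/C(C)=O | intermediate
4 | (E)-1,1,1-trifluoro-7,7-dimethoxyhept-5-ene-2,4-dione | COC(OC)/C=C/C(=O)CC(=O)C(F)(F)F | intermediate
5 | (E)-1-diazo-5,5-dimethoxypent-3-en-2-one | COC(OC)/C=C/C(=O)C=[N+]=[N-] | intermediate
6 | isobutyraldehyde | CC(C)C=O | starting material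
7 | triethyl phosphonoacetate | CCOC(=O)CP(=O)(OCC)OCC | starting material
8 | ethyl (E)-4-methylpent-2-enoate | CCOC(=O)/C=C/C(C)C | intermediate
9 | lithium (3E)-1,1-dibromo-5-methylhexa-1,3-dien-2-olate | [Li+].[O-]C(=C(Br)Br)/C=C/C(C)C | intermediate
10 | lithium (E)-5-methylhex-3-en-1-yn-1-olate | [Li+].[O-]C#C/C=C/C(C)C | intermediate
11 | (E)-5-methyl-1-(triisopropylsilyloxy)hex-3-en-1-yne | CC(C)/C=C/C#CO[Si](C(C)C)(C(C)C)C(C)C | intermediate
12 | (E)-5,5-dimethoxypenta-1,3-dien-1-one | COC(OC)/C=C/C=C=O | intermediate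
13 | 4-[(E)-3,3-dimethoxyprop-1-enyl]-2-[(E)-3-methylbut-1-enyl]-3-(triisopropylsilyloxy)cyclobut-2-en-1-one (racemic) | COC(OC)/C=C/C1C(=O)C(/C=C/C(C)C)=C1O[Si](C(C)C)(C(C)C)C(C)C | intermediate
14 | (3E,5E)-7,7-dimethoxy-2-[(E)-3-methylbut-1-enyl]-3-(triisopropylsilyloxy)hepta-1,3,5-trien-1-one (ketene carbon and C5 cis across C3=C4) | CC(C)/C=C/C(=C=O)/C(O[Si](C(C)C)(C(C)C)C(C)C)=C\C=C\C(OC)OC | intermediate
15 | 6-(dimethoxymethyl)-2-[(E)-3-methylbut-1-enyl]-3-(triisopropylsilyloxy)cyclohexa-2,4-dien-1-one (racemic) | COC(OC)C1C=CC(O[Si](C(C)C)(C(C)C)C(C)C)=C(/C=C/C(C)C)C1=O | intermediate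
16 | 6-(dimethoxymethyl)-2-[(E)-3-methylbut-1-enyl]-3-(triisopropylsilyloxy)phenol | COC(OC)c1ccc(O[Si](C(C)C)(C(C)C)C(C)C)c(/C=C/C(C)C)c1O | intermediate
17 | [4-(dimethoxymethyl)-3-methoxy-2-[(E)-3-methylbut-1-enyl]phenoxy]triisopropylsilane | COC(OC)c1ccc(O[Si](C(C)C)(C(C)C)C(C)C)c(/C=C/C(C)C)c1OC | intermediate
18 | 2-methoxy-3-[(E)-3-methylbut-1-enyl]-4-(triisopropylsilyloxy)benzaldehyde | O=Cc1ccc(O[Si](C(C)C)(C(C)C)C(C)C)c(/C=C/C(C)C)c1OC | intermediate
19 | [3-methoxy-4-(2-methoxyethenyl)-2-[(E)-3-methylbut-1-enyl]phenoxy]triisopropylsilane (E/Z mixture at the enol ether) | COC=Cc1ccc(O[Si](C(C)C)(C(C)C)C(C)C)c(/C=C/C(C)C)c1OC | intermediate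
20 | 2-{2-methoxy-3-[(E)-3-methylbut-1-enyl]-4-(triisopropylsilyloxy)phenyl}acetaldehyde | O=CCc1ccc(O[Si](C(C)C)(C(C)C)C(C)C)c(/C=C/C(C)C)c1OC | intermediate
21 | phloroglucinol | Oc1cc(O)cc(O)c1 | starting material
22 | 5-(triisopropylsilyloxy)benzene-1,3-diol | Oc1cc(O)cc(O[Si](C(C)C)(C(C)C)C(C)C)c1 | intermediate
23 | [3,5-bis(methoxymethoxy)phenoxy]triisopropylsilane | COCOc1cc(OCOC)cc(O[Si](C(C)C)(C(C)C)C(C)C)c1 | intermediate
24 | [2,6-bis(methoxymethoxy)-4-(triisopropylsilyloxy)phenyl]lithium | [Li]c1c(OCOC)cc(O[Si](C(C)C)(C(C)C)C(C)C)cc1OCOC | intermediate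
25 | [3,5-bis(methoxymethoxy)-4-(3-methylbut-2-enyl)phenoxy]triisopropylsilane | COCOc1cc(O[Si](C(C)C)(C(C)C)C(C)C)cc(OCOC)c1CC=C(C)C | intermediate
26 | 3,5-bis(methoxymethoxy)-4-(3-methylbut-2-enyl)phenol | COCOc1cc(O)cc(OCOC)c1CC=C(C)C | intermediate
27 | 5-(1-ethoxyethoxy)-1,3-bis(methoxymethoxy)-2-(3-methylbut-2-enyl)benzene (racemic) | CCOC(C)Oc1cc(OCOC)c(CC=C(C)C)c(OCOC)c1 | intermediate
28 | [2-(1-ethoxyethoxy)-4,6-bis(methoxymethoxy)-5-(3-methylbut-2-enyl)phenyl]lithium | [Li]c1c(OC(C)OCC)cc(OCOC)c(CC=C(C)C)c1OCOC | intermediate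
29 | dichloro[2-(1-ethoxyethoxy)-4,6-bis(methoxymethoxy)-5-(3-methylbut-2-enyl)phenyl]cerium | Cl[Ce](Cl)c1c(OC(C)OCC)cc(OCOC)c(CC=C(C)C)c1OCOC | intermediate
30 | 1-[2-(1-ethoxyethoxy)-4,6-bis(methoxymethoxy)-5-(3-methylbut-2-enyl)phenyl]-2-{2-methoxy-3-[(E)-3-methylbut-1-enyl]-4-(triisopropylsilyloxy)phenyl}ethanol (diastereomer mixture) | CCOC(C)Oc1cc(OCOC)c(CC=C(C)C)c(OCOC)c1C(O)Cc1ccc(O[Si](C(C)C)(C(C)C)C(C)C)c(/C=C/C(C)C)c1OC | intermediate
31 | 1-[2-(1-ethoxyethoxy)-4,6-bis(methoxymethoxy)-5-(3-methylbut-2-enyl)phenyl]-2-{2-methoxy-3-[(E)-3-methylbut-1-enyl]-4-(triisopropylsilyloxy)phenyl}ethanone (racemic at the acetal carbon) | CCOC(C)Oc1cc(OCOC)c(CC=C(C)C)c(OCOC)c1C(=O)Cc1ccc(O[Si](C(C)C)(C(C)C)C(C)C)c(/C=C/C(C)C)c1OC | intermediate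
32 | 1-[2-hydroxy-4,6-bis(methoxymethoxy)-5-(3-methylbut-2-enyl)phenyl]-2-{2-methoxy-3-[(E)-3-methylbut-1-enyl]-4-(triisopropylsilyloxy)phenyl}ethanone | COCOc1cc(O)c(C(=O)Cc2ccc(O[Si](C(C)C)(C(C)C)C(C)C)c(/C=C/C(C)C)c2OC)c(OCOC)c1CC=C(C)C | intermediate
33 | 3-(dimethylamino)-1-[2-hydroxy-4,6-bis(methoxymethoxy)-5-(3-methylbut-2-enyl)phenyl]-2-{2-methoxy-3-[(E)-3-methylbut-1-enyl]-4-(triisopropylsilyloxy)phenyl}prop-2-en-1-one (enamine geometry not defined) | CN(C)C=C(C(=O)c1c(O)cc(OCOC)c(CC=C(C)C)c1OCOC)c1ccc(O[Si](C(C)C)(C(C)C)C(C)C)c(/C=C/C(C)C)c1OC | intermediate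
34 | 5,7-bis(methoxymethoxy)-3-{2-methoxy-3-[(E)-3-methylbut-1-enyl]-4-(triisopropylsilyloxy)phenyl}-6-(3-methylbut-2-enyl)-4H-chromen-4-one | COCOc1cc2occ(-c3ccc(O[Si](C(C)C)(C(C)C)C(C)C)c(/C=C/C(C)C)c3OC)c(=O)c2c(OCOC)c1CC=C(C)C | intermediate
35 | lithium 5,7-bis(methoxymethoxy)-3-{2-methoxy-3-[(E)-3-methylbut-1-enyl]-4-(triisopropylsilyloxy)phenyl}-6-(3-methylbut-2-enyl)-2H-chromen-4-olate | [Li+].[O-]C1=C(c2ccc(O[Si](C(C)C)(C(C)C)C(C)C)c(/C=C/C(C)C)c2OC)COc2cc(OCOC)c(CC=C(C)C)c(OCOC)c21 | intermediate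
36 | allyl 5,7-bis(methoxymethoxy)-3-{2-methoxy-3-[(E)-3-methylbut-1-enyl]-4-(triisopropylsilyloxy)phenyl}-6-(3-methylbut-2-enyl)-2H-chromen-4-yl carbonate | C=CCOC(=O)OC1=C(c2ccc(O[Si](C(C)C)(C(C)C)C(C)C)c(/C=C/C(C)C)c2OC)COc2cc(OCOC)c(CC=C(C)C)c(OCOC)c21 | intermediate
37 | (3S)-5,7-bis(methoxymethoxy)-3-{2-methoxy-3-[(E)-3-methylbut-1-enyl]-4-(triisopropylsilyloxy)phenyl}-6-(3-methylbut-2-enyl)chroman-4-one | COc1c([C@H]2COc3cc(OCOC)c(CC=C(C)C)c(OCOC)c3C2=O)ccc(O[Si](C(C)C)(C(C)C)C(C)C)c1/C=C/C(C)C | intermediate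
38 | (3S)-5,7-dihydroxy-3-{2-methoxy-3-[(E)-3-methylbut-1-enyl]-4-(triisopropylsilyloxy)phenyl}-6-(3-methylbut-2-enyl)chroman-4-one | COc1c([C@H]2COc3cc(O)c(CC=C(C)C)c(O)c3C2=O)ccc(O[Si](C(C)C)(C(C)C)C(C)C)c1/C=C/C(C)C | intermediate
39 | (3S)-5,7-dihydroxy-3-{4-hydroxy-2-methoxy-3-[(E)-3-methylbut-1-enyl]phenyl}-6-(3-methylbut-2-enyl)chroman-4-one | COc1c([C@H]2COc3cc(O)c(CC=C(C)C)c(O)c3C2=O)ccc(O)c1/C=C/C(C)C | target

**Count**

Total steps: 20. Longest linear sequence: 13 steps (for example steps 1, 2, 5, 6, 7 and 13 to 20).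

**Steps most likely to fail**

Step 5. The ketocarbene may be lost to pathways other than the Wolff shift, and the conjugated ynol ether or the alkenyl-substituted ketene 14 may oligomerise before the 6π closure. The fallback gives up the benzannulation and decorates a preformed resorcinol core by cross-coupling. It sets out from 6, which chromium-mediated boron olefination (CrCl2, LiI, Cl2CHB(pin), THF) should convert into (E)-4,4,5,5-tetramethyl-2-(3-methylbut-1-enyl)-1,3,2-dioxaborolane F1. Commercial 2-iodoresorcinol is ortho-formylated (MgCl2, Et3N, paraformaldehyde, MeCN) to 2,4-dihydroxy-3-iodobenzaldehyde F2, silylated at the non-chelated hydroxyl (i-Pr3SiCl, imidazole) to 2-hydroxy-3-iodo-4-(triisopropylsilyloxy)benzaldehyde F3, and methylated (MeI, K2CO3) to 3-iodo-2-methoxy-4-(triisopropylsilyloxy)benzaldehyde F4. Suzuki–Miyaura coupling of F4 with F1 (PdCl2(dppf), K3PO4, dioxane–water, 80 °C) comes back to the route at 18.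

Step 18. Facial discrimination in the protonation of the palladium enolate may be too low, because the aryl group carries only one ortho substituent, and protonation outside the catalyst may erode it further. The fallback sets the centre by reduction under dynamic kinetic resolution. It sets out from 34: asymmetric transfer hydrogenation (RuCl(p-cymene)[(S,S)-TsDPEN] or its antipode, HCO2H/Et3N) should reduce both the C2=C3 bond and the ketone to give cis-(3S,4S)-5,7-bis(methoxymethoxy)-3-{2-methoxy-3-[(E)-3-methylbut-1-enyl]-4-(triisopropylsilyloxy)phenyl}-6-(3-methylbut-2-enyl)chroman-4-ol F5. Buffered Dess–Martin oxidation of the alcohol then comes back to the route at 37.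

Step 19. Acid-mediated enolisation may erode the C3 configuration, and the prenyl group may cyclise onto a freed neighbouring phenol. The fallback moves the acid step to an achiral stage and carries silyl ethers through the stereocentre-forming step. It sets out from 34: the methoxymethyl groups are removed there (HCl, MeOH) to give 5,7-dihydroxy-3-{2-methoxy-3-[(E)-3-methylbut-1-enyl]-4-(triisopropylsilyloxy)phenyl}-6-(3-methylbut-2-enyl)-4H-chromen-4-one F6. Both phenols are silylated (t-BuMe2SiOTf, 2,6-lutidine) to the 5,7-bis(tert-butyldimethylsilyloxy) isoflavone F7. Conjugate reduction and trapping as in step 17 give the allyl enol carbonate F8, and decarboxylative protonation as in step 18 gives the (3S)-5,7-bis(tert-butyldimethylsilyloxy) isoflavanone F9. One buffered fluoride treatment (HF·pyridine, pyridine, THF) removes all three silyl groups and comes back to the route at 39.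

**Further compounds**

F1 | step 5 | (E)-4,4,5,5-tetramethyl-2-(3-methylbut-1-enyl)-1,3,2-dioxaborolane | CC(C)/C=C/B1OC(C)(C)C(C)(C)O1
F2 | step 5 | 2,4-dihydroxy-3-iodobenzaldehyde | O=Cc1ccc(O)c(I)c1O
F3 | step 5 | 2-hydroxy-3-iodo-4-(triisopropylsilyloxy)benzaldehyde | O=Cc1ccc(O[Si](C(C)C)(C(C)C)C(C)C)c(I)c1O
F4 | step 5 | 3-iodo-2-methoxy-4-(triisopropylsilyloxy)benzaldehyde | COc1c(C=O)ccc(O[Si](C(C)C)(C(C)C)C(C)C)c1I
F5 | step 18 | cis-(3S,4S)-5,7-bis(methoxymethoxy)-3-{2-methoxy-3-[(E)-3-methylbut-1-enyl]-4-(triisopropylsilyloxy)phenyl}-6-(3-methylbut-2-enyl)chroman-4-ol | COc1c([C@H]2COc3cc(OCOC)c(CC=C(C)C)c(OCOC)c3[C@H]2O)ccc(O[Si](C(C)C)(C(C)C)C(C)C)c1/C=C/C(C)C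
F6 | step 19 | 5,7-dihydroxy-3-{2-methoxy-3-[(E)-3-methylbut-1-enyl]-4-(triisopropylsilyloxy)phenyl}-6-(3-methylbut-2-enyl)-4H-chromen-4-one | COc1c(-c2coc3cc(O)c(CC=C(C)C)c(O)c3c2=O)ccc(O[Si](C(C)C)(C(C)C)C(C)C)c1/C=C/C(C)C
F7 | step 19 | 5,7-bis(tert-butyldimethylsilyloxy)-3-{2-methoxy-3-[(E)-3-methylbut-1-enyl]-4-(triisopropylsilyloxy)phenyl}-6-(3-methylbut-2-enyl)-4H-chromen-4-one | COc1c(-c2coc3cc(O[Si](C)(C)C(C)(C)C)c(CC=C(C)C)c(O[Si](C)(C)C(C)(C)C)c3c2=O)ccc(O[Si](C(C)C)(C(C)C)C(C)C)c1/C=C/C(C)C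
F8 | step 19 | allyl 5,7-bis(tert-butyldimethylsilyloxy)-3-{2-methoxy-3-[(E)-3-methylbut-1-enyl]-4-(triisopropylsilyloxy)phenyl}-6-(3-methylbut-2-enyl)-2H-chromen-4-yl carbonate | C=CCOC(=O)OC1=C(c2ccc(O[Si](C(C)C)(C(C)C)C(C)C)c(/C=C/C(C)C)c2OC)COc2cc(O[Si](C)(C)C(C)(C)C)c(CC=C(C)C)c(O[Si](C)(C)C(C)(C)C)c21
F9 | step 19 | (3S)-5,7-bis(tert-butyldimethylsilyloxy)-3-{2-methoxy-3-[(E)-3-methylbut-1-enyl]-4-(triisopropylsilyloxy)phenyl}-6-(3-methylbut-2-enyl)chroman-4-one | COc1c([C@H]2COc3cc(O[Si](C)(C)C(C)(C)C)c(CC=C(C)C)c(O[Si](C)(C)C(C)(C)C)c3C2=O)ccc(O[Si](C(C)C)(C(C)C)C(C)C)c1/C=C/C(C)C
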